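## The problem

Compound 19 is a cis-fused 3,7-dioxabicyclo[3.3.0]octan-8-one. With the numbering used throughout (C1 alpha to the lactone carbonyl C8, C2 carrying the 3,4-dihydroxyphenyl ring, O3, C4H2, C5, C6 carrying the 3,4,5-trihydroxyphenyl ring, O7, C8), it is a 2-aryltetrahydrofuran (C1, C2, O3, C4, C5) fused through the C1–C5 bond to a gamma-aryl butyrolactone (C1, C5, C6, O7, C8). Four contiguous stereocentres, (1S,2S,5R,6S), must be set: the ring-fusion hydrogens are cis, and both aryl groups lie on the convex face, the C2 aryl trans to C8 and the C6 aryl trans to C4. C5 is the pivot: once it is fixed absolutely, C1 can only follow (a trans fusion of the two five-membered rings is not accessible), C2 can be set against it across the tetrahydrofuran ring, and C6 can be set by 1,2-induction from it. The five phenolic hydroxyls, a catechol and a pyrogallol, are oxidised easily, most of all as phenoxides, so they must stay masked to the end and be released without base. The benzylic C2–O3 and C6–O7 bonds are open to hydrogenolysis and to acid ionisation, and an enolate at C1 of the finished lactone can expel O3, so long hydrogenations, strong acids and hot basic media are excluded late in the route. A short synthesis is possible because O3–C4–C5, with C6 attached to C5, is an alkoxide-bearing allyl unit in disguise, while C1–C2, with an acyl group on C1 and an aryl group on C2, is the double bond of an arylidene malonate.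

## Retrosynthesis

**19 ⇒ 18 (five O–Si bonds).** The phenols are carried as tert-butyldimethylsilyl (TBS) ethers in pentasilyl lactone 18. Benzyl ethers would need a long hydrogenolysis of a product with two benzylic C–O bonds, and acetal or methyl ethers would need acid or Lewis acid at the same bonds. The forward step needs only buffered fluoride, which keeps the liberated phenols protonated and C1 un-enolised.

**18 ⇒ 16 (the C1–carboxyl bond).** Lactone 18 is traced to benzyl ester 16, the remnant of a geminal diester at C1. A methyl ester here would have to be removed by halide in a hot, wet dipolar solvent. Those conditions strip aryl silyl ethers and pass through a C1 enolate that can eject O3. A benzyl ester is cleaved by a short hydrogenolysis, and the free acid 17 then loses carbon dioxide thermally through the neutral lactone enol. The only demand on the forward step is that the enol ketonises to the cis ring fusion, which is the only fusion available.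

**16 ⇒ 14 (the O7–C8 bond and the C6–H bond).** The lactone is opened to alkoxide 15 and C6 is returned to the ketone level in aryl ketone 14. The neighbouring cut, the C6–aryl bond formed by adding an aryl nucleophile to aldehyde 7, is one operation shorter but was set aside on stereochemical grounds. In the Felkin–Anh arrangement the incoming group enters anti to the quaternary C1; if that group is the aryl, lactonisation places it cis to C4, the C6 epimer of the target. If the incoming group is hydride and the aryl is already in place, the same facial preference gives the required (6S) centre. Ketone 14 is monocyclic and has two stereocentres fewer than 16. The forward step needs a bulky hydride and spontaneous closure of 15 onto the one ester it can reach, the cis one.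

**14 ⇒ 8 + 10 (the C6–aryl bond).** The ketone is cut into acid 8, used as its chloride 11, and aryl bromide 10, used as arylzinc chloride 13 made through aryllithium 12. A Friedel–Crafts acylation of a pyrogallol triether would acylate next to oxygen and give the wrong substitution pattern. A lithium or magnesium aryl on an acid derivative would not respect the two benzyl esters. A palladium-catalysed acylation of the zinc reagent is convergent and mild. The forward step must not enolise C5, which is alpha to the new carbonyl and beta to O3.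

**8 ⇒ 6 (the C6=CH2 bond).** The carboxyl group of 8 comes from the vinyl group of cycloadduct 6 by ozonolysis and chlorite oxidation in one flask, through aldehyde 7. The terminal carbon is lost, and nothing else in the molecule changes.

**6 ⇒ 4 + 5 (the O3–C2 and C1–C5 bonds; the key step).** The tetrahydrofuran is cut into arylidene malonate 4 and racemic 2-vinyloxirane 5. This cut removes a ring and two stereocentres at once, uses the vinyl group as the latent C6 carbonyl, and leaves C1 quaternary. A quaternary C1 has no acidic hydrogen, so O3 cannot be lost by beta-elimination in any of the following steps until the lactone is complete. The forward reaction must give the five-membered ring, the C2 aryl trans to the C5 vinyl group, and one absolute configuration at C5 from racemic 5.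

**4 ⇒ 2 + 3, 2 ⇒ 1, 10 ⇒ 9.** Malonate 4 comes from a Knoevenagel condensation of silylated aldehyde 2 with dibenzyl malonate 3. Aldehyde 2 and bromide 10 come from silylation of 3,4-dihydroxybenzaldehyde 1 and 5-bromobenzene-1,2,3-triol 9, all commercial.

## Roads not taken

**Alternative 1:** The C6–C5 and C1–C2 bonds are cut. A lithiated dithiane A3 (from the pyrogallol aldehyde) adds to C5 of the menthyloxyfuranone A2 anti to the auxiliary, and the lactone enolate is trapped by aldehyde 2 to give A1.
- Merits: two C–C bonds and both aryl groups arrive in one flask. The absolute configuration of C5 and C1 comes from a cheap crystalline auxiliary by substrate control, which is more dependable than matching a ligand to a new acceptor. In this respect it is the stronger plan.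
- Weak points: no ring of the target is closed, and the lactone in A1 is the wrong one. Its acetal carbon is C4, which must come down to the ether level while C8 stays at the acid level and is relactonised onto O7. The C2 carbinol centre is formed without control. C6 appears only after the dithiane is removed, by oxidative or thiophilic-metal conditions next to five silyloxy groups, and the ketone is then reduced selectively.
- Comparison: the chosen plan sets against this a catalytic asymmetric ring construction that delivers C4 and C8 at their final oxidation levels and C2 in place, at the price of less certain absolute control in one step.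

**Alternative 2:** The C1–C5 and O3–C4 bonds are cut. Rh2(OAc)4 converts the allylic diazo keto ester A5 into the lactone-fused cyclopropane A6, and MgI2 in the same flask opens the C1–C4 bond and closes O3–C4 to give the dihydrofuran-fused lactone A4.
- Merits: both rings form in one operation from an acyclic ester. C6 is set beforehand in an enantioenriched aryl vinyl carbinol and should direct C5 in the intramolecular cyclopropanation. On paper the route is shorter than the chosen one.
- Weak points: the ester of a secondary benzylic allylic alcohol on an electron-rich ring ionises readily. A rhodium carbenoid next to two electron-rich arenes has competing pathways. A4 still lacks C1 and C2. The tetrasubstituted push–pull C1=C2 bond is hard to reduce; syn hydrogenation from the convex face would put the C2 aryl on the concave face, the epimer of the target, and the hydrogenation itself endangers the benzylic C–O bonds.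
- Comparison: the chosen plan is longer but sets C2 in the ring-forming step and never has to correct it.

**Alternative 3:** The C1–C5 and O7–C6 bonds are cut. Mn(OAc)3 with Cu(OAc)2 oxidises the cinnamyl ether malonate A8 to a C1 radical, which cyclises onto the alkene; the C6 radical is oxidised to the cation and captured by a tert-butyl ester to give A7.
- Merits: this is the shortest route. Two rings and three stereocentres arise from C2 alone, and A7 is two operations from the target. It is clearly ahead in step count.
- Weak points: the absolute configuration rests on C2 of A8, a beta-alkoxy malonate with an acidic C1 hydrogen. It can racemise by retro-oxa-Michael reaction and has no established enantioselective entry. Trivalent manganese and divalent copper in warm acetic acid are one-electron oxidants for the pentasilyloxy substrate, above all for the trioxygenated styrene. The relation of C2 to C5 in the radical closure is only moderately controlled.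
- Comparison: the chosen plan gives up about three steps for non-oxidative conditions, catalytic absolute control and separately adjustable C2, C5 and C6.

Key step: step 3

Assumption: the (R,R) ligand is taken to give the (2R,4R) enantiomer of 6; the sense of induction on this acceptor is to be checked by correlation on the first batch, and the (S,S) ligand would replace it without other change.

## Route

Abbreviations: TBS = tert-butyldimethylsilyl, TBSO = tert-butyldimethylsilyloxy.

Step 1
Reactants: 1 3,4-dihydroxybenzaldehyde
Product: 2 3,4-bis(tert-butyldimethylsilyloxy)benzaldehyde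
Conditions: TBSCl (2.5 equiv), imidazole (5 equiv), DMF, rt
Reagents that add atoms: tert-butyldimethylsilyl chloride, CC(C)(C)[Si](C)(C)Cl
Why: Standard silylation of phenols with a silyl chloride and imidazole; no stereocentre is involved.

Step 2
Reactants: 2 3,4-bis(tert-butyldimethylsilyloxy)benzaldehyde; 3 dibenzyl malonate
Product: 4 dibenzyl 2-[3,4-bis(tert-butyldimethylsilyloxy)benzylidene]malonate
Conditions: piperidine (0.1 equiv), AcOH (0.1 equiv), toluene, reflux, azeotropic removal of water
Reagents that add atoms: none
Why: Knoevenagel condensation under piperidinium acetate catalysis; water removal drives it to completion, and the alkene carries two identical esters so no geometry has to be controlled.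

Step 3
Reactants: 4 dibenzyl 2-[3,4-bis(tert-butyldimethylsilyloxy)benzylidene]malonate; 5 2-vinyloxirane (racemic)
Product: 6 dibenzyl (2R,4R)-2-[3,4-bis(tert-butyldimethylsilyloxy)phenyl]-4-vinyloxolane-3,3-dicarboxylate
Conditions: Pd2(dba)3·CHCl3 (2.5 mol%), (R,R)-DACH-phenyl ligand N,N'-[(1R,2R)-cyclohexane-1,2-diyl]bis[2-(diphenylphosphino)benzamide] (7.5 mol%), 5 (2 equiv), THF, 0 °C → rt
Reagents that add atoms: none
Why: Zerovalent palladium opens 5 with inversion to a zwitterion, a primary alkoxide tethered to a pi-allyl complex of divalent palladium; the alkoxide adds to the benzylidene carbon of 4 (O3–C2), and the resulting malonate anion attacks the substituted allyl terminus anti to the metal (C1–C5), releasing the catalyst. The closest known reaction is the zerovalent-palladium-catalysed (3+2) cycloaddition of vinyl epoxides with doubly activated alkenes such as arylidene malonates, including ligand-controlled dynamic kinetic asymmetric versions. The tetrahydrofuran closes by 5-exo-trig attack of the malonate carbon on the allyl terminus that carries the CH2O arm; attack at the far terminus would give a seven-membered ring and is not expected to compete. The C5 centre (C4 of the oxolane) is set by the ligand: the diastereomeric pi-allyl complexes from racemic 5 interconvert by pi–sigma–pi isomerisation faster than the ring closes, so the chiral pocket funnels both enantiomers of 5 to one configuration. The C2 centre is set relative to C5 in the closing transition state: because the oxa-Michael addition to a malonate acceptor is reversible, both C2 epimers of the open anion are available, and the one that closes with the aryl group pseudo-equatorial and away from the ligand-bearing allyl face, trans to the vinyl group, should be drained. The step therefore needs branched regioselectivity, trans diastereoselectivity and enantioselectivity, secured in turn by the tether, by the reversibility that the stabilised malonate anion provides, and by the ligand. Benzyl esters and aryl silyl ethers are inert to the catalyst.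

Step 4
Reactants: 6 dibenzyl (2R,4R)-2-[3,4-bis(tert-butyldimethylsilyloxy)phenyl]-4-vinyloxolane-3,3-dicarboxylate
Product: 8 (3R,5R)-4,4-bis(benzyloxycarbonyl)-5-[3,4-bis(tert-butyldimethylsilyloxy)phenyl]oxolane-3-carboxylic acid, via aldehyde 7 (not isolated)
Conditions: O3, acetone/H2O (95:5), 0 °C, to the point of alkene consumption; N2 purge; then 2-methyl-2-butene, NaClO2, NaH2PO4, H2O, 0 °C → rt
Reagents that add atoms: ozone, [O-][O+]=O; sodium chlorite, [Na+].[O-]Cl=O
Why: Ozonolysis in wet acetone gives the aldehyde directly because water intercepts the carbonyl oxide, and Pinnick oxidation in the same flask takes it to the acid. The medium stays weakly acidic, so the C5 hydrogen (alpha to the carbonyl, beta to O3) is neither epimerised nor eliminated; the alkene reacts with ozone far faster than the silyloxyarene, and 2-methyl-2-butene removes HOCl.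

Step 5
Reactants: 9 5-bromobenzene-1,2,3-triol
Product: 10 5-bromo-1,2,3-tris(tert-butyldimethylsilyloxy)benzene
Conditions: TBSCl (3.6 equiv), imidazole (7 equiv), DMF, rt → 40 °C
Reagents that add atoms: tert-butyldimethylsilyl chloride, CC(C)(C)[Si](C)(C)Cl
Why: Exhaustive silylation of the three phenols with a silyl chloride and imidazole; gentle warming completes the hindered central position.

Step 6
Reactants: 8 (3R,5R)-4,4-bis(benzyloxycarbonyl)-5-[3,4-bis(tert-butyldimethylsilyloxy)phenyl]oxolane-3-carboxylic acid; 10 5-bromo-1,2,3-tris(tert-butyldimethylsilyloxy)benzene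
Product: 14 dibenzyl (2R,4R)-2-[3,4-bis(tert-butyldimethylsilyloxy)phenyl]-4-[3,4,5-tris(tert-butyldimethylsilyloxy)benzoyl]oxolane-3,3-dicarboxylate, via acid chloride 11 (not isolated), via aryllithium 12 (not isolated), via arylzinc chloride 13 (not isolated)
Conditions: 8, 1-chloro-N,N,2-trimethylprop-1-en-1-amine, CH2Cl2, 0 °C → rt, then solvent exchange to THF; separately 10, n-BuLi, THF, −78 °C, then ZnCl2, −78 → 0 °C; combine, Pd(PPh3)4 (5 mol%), THF, 0 °C → rt
Reagents that add atoms: none
Why: Negishi acylation: the chloroenamine forms the acid chloride without base or HCl, bromine–lithium exchange and transmetalation give the arylzinc chloride, and palladium couples the two. The zinc reagent tolerates the benzyl esters and is too weakly basic to enolise C5, and the aryllithium has no silyloxy group ortho to the metal, so silyl migration cannot occur.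

Step 7
Reactants: 14 dibenzyl (2R,4R)-2-[3,4-bis(tert-butyldimethylsilyloxy)phenyl]-4-[3,4,5-tris(tert-butyldimethylsilyloxy)benzoyl]oxolane-3,3-dicarboxylate
Product: 16 benzyl (1S,2R,5R,6S)-2-[3,4-bis(tert-butyldimethylsilyloxy)phenyl]-8-oxo-6-[3,4,5-tris(tert-butyldimethylsilyloxy)phenyl]-3,7-dioxabicyclo[3.3.0]octane-1-carboxylate, via lithium alkoxide 15 (not isolated)
Conditions: LiBH(s-Bu)3 (1.2 equiv), THF, −78 °C → rt; aq. NH4Cl
Reagents that add atoms: none
Why: Felkin–Anh reduction of an alpha-branched aryl ketone by a bulky hydride: hydride enters anti to the quaternary C1 with the aryl group lying over the C5 hydrogen, which sets (6S) (a chelate through O3 would give the same result). The alkoxide then closes the gamma-lactone by acyl substitution on the only ester it can reach, the cis one, so the ring fusion is cis and the remaining ester ends on the convex face.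

Step 8
Reactants: 16 benzyl (1S,2R,5R,6S)-2-[3,4-bis(tert-butyldimethylsilyloxy)phenyl]-8-oxo-6-[3,4,5-tris(tert-butyldimethylsilyloxy)phenyl]-3,7-dioxabicyclo[3.3.0]octane-1-carboxylate
Product: 18 (1S,2S,5R,6S)-2-[3,4-bis(tert-butyldimethylsilyloxy)phenyl]-6-[3,4,5-tris(tert-butyldimethylsilyloxy)phenyl]-3,7-dioxabicyclo[3.3.0]octan-8-one, via carboxylic acid 17 (not isolated)
Conditions: H2 (1 atm), Pd/C (10%), EtOAc, rt, stopped at one equivalent; filter; then toluene, 100 °C
Reagents that add atoms: none
Why: Hydrogenolysis of a primary benzyl ester is much faster than cleavage of the hindered secondary benzylic C–O bonds flanked by silyloxy groups, and the resulting beta-carbonyl acid decarboxylates thermally through a cyclic transition state to the lactone enol. Ketonisation can give only the cis-fused lactone, which sets (1S), and the neutral path avoids a C1 enolate that could expel O3.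

Step 9
Reactants: 18 (1S,2S,5R,6S)-2-[3,4-bis(tert-butyldimethylsilyloxy)phenyl]-6-[3,4,5-tris(tert-butyldimethylsilyloxy)phenyl]-3,7-dioxabicyclo[3.3.0]octan-8-one
Product: 19 (1S,2S,5R,6S)-2-(3,4-dihydroxyphenyl)-6-(3,4,5-trihydroxyphenyl)-3,7-dioxabicyclo[3.3.0]octan-8-one
Conditions: Bu4NF (6 equiv), AcOH (6 equiv), THF, 0 °C → rt, under argon
Reagents that add atoms: none
Why: Fluoride cleavage of aryl silyl ethers; the acetic acid buffer keeps the phenols protonated, which protects them from air oxidation and prevents enolisation at C1 with loss of O3, so no stereocentre is touched.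

## Compound list

1 | 3,4-dihydroxybenzaldehyde | O=Cc1ccc(O)c(O)c1 | starting material
2 | 3,4-bis(tert-butyldimethylsilyloxy)benzaldehyde | O=Cc1ccc(O[Si](C)(C)C(C)(C)C)c(O[Si](C)(C)C(C)(C)C)c1 | intermediate
3 | dibenzyl malonate | O=C(CC(=O)OCc1ccccc1)OCc1ccccc1 | starting material
4 | dibenzyl 2-[3,4-bis(TBSO)benzylidene]malonate | O=C(OCc1ccccc1)C(=Cc2ccc(O[Si](C)(C)C(C)(C)C)c(O[Si](C)(C)C(C)(C)C)c2)C(=O)OCc3ccccc3 | intermediate
5 | 2-vinyloxirane (racemic) | C=CC1CO1 | starting material
6 | dibenzyl (2R,4R)-2-[3,4-bis(TBSO)phenyl]-4-vinyloxolane-3,3-dicarboxylate | C=C[C@H]1CO[C@H](c2ccc(O[Si](C)(C)C(C)(C)C)c(O[Si](C)(C)C(C)(C)C)c2)C1(C(=O)OCc3ccccc3)C(=O)OCc4ccccc4 | intermediate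
7 | dibenzyl (2R,4R)-2-[3,4-bis(TBSO)phenyl]-4-formyloxolane-3,3-dicarboxylate (not isolated) | O=C[C@H]1CO[C@H](c2ccc(O[Si](C)(C)C(C)(C)C)c(O[Si](C)(C)C(C)(C)C)c2)C1(C(=O)OCc3ccccc3)C(=O)OCc4ccccc4 | intermediate
8 | (3R,5R)-4,4-bis(benzyloxycarbonyl)-5-[3,4-bis(TBSO)phenyl]oxolane-3-carboxylic acid | OC(=O)[C@H]1CO[C@H](c2ccc(O[Si](C)(C)C(C)(C)C)c(O[Si](C)(C)C(C)(C)C)c2)C1(C(=O)OCc3ccccc3)C(=O)OCc4ccccc4 | intermediate
9 | 5-bromobenzene-1,2,3-triol | Oc1cc(Br)cc(O)c1O | starting material
10 | 5-bromo-1,2,3-tris(tert-butyldimethylsilyloxy)benzene | Brc1cc(O[Si](C)(C)C(C)(C)C)c(O[Si](C)(C)C(C)(C)C)c(O[Si](C)(C)C(C)(C)C)c1 | intermediate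
11 | dibenzyl (2R,4R)-2-[3,4-bis(TBSO)phenyl]-4-(chlorocarbonyl)oxolane-3,3-dicarboxylate (not isolated) | ClC(=O)[C@H]1CO[C@H](c2ccc(O[Si](C)(C)C(C)(C)C)c(O[Si](C)(C)C(C)(C)C)c2)C1(C(=O)OCc3ccccc3)C(=O)OCc4ccccc4 | intermediate
12 | [3,4,5-tris(TBSO)phenyl]lithium (not isolated) | [Li]c1cc(O[Si](C)(C)C(C)(C)C)c(O[Si](C)(C)C(C)(C)C)c(O[Si](C)(C)C(C)(C)C)c1 | intermediate
13 | [3,4,5-tris(TBSO)phenyl]zinc chloride (not isolated) | Cl[Zn]c1cc(O[Si](C)(C)C(C)(C)C)c(O[Si](C)(C)C(C)(C)C)c(O[Si](C)(C)C(C)(C)C)c1 | intermediate
14 | dibenzyl (2R,4R)-2-[3,4-bis(TBSO)phenyl]-4-[3,4,5-tris(TBSO)benzoyl]oxolane-3,3-dicarboxylate | O=C(c5cc(O[Si](C)(C)C(C)(C)C)c(O[Si](C)(C)C(C)(C)C)c(O[Si](C)(C)C(C)(C)C)c5)[C@H]1CO[C@H](c2ccc(O[Si](C)(C)C(C)(C)C)c(O[Si](C)(C)C(C)(C)C)c2)C1(C(=O)OCc3ccccc3)C(=O)OCc4ccccc4 | intermediate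
15 | lithium alkoxide of dibenzyl (2R,4R)-2-[3,4-bis(TBSO)phenyl]-4-{(S)-hydroxy[3,4,5-tris(TBSO)phenyl]methyl}oxolane-3,3-dicarboxylate (not isolated) | [Li]O[C@H](c5cc(O[Si](C)(C)C(C)(C)C)c(O[Si](C)(C)C(C)(C)C)c(O[Si](C)(C)C(C)(C)C)c5)[C@H]1CO[C@H](c2ccc(O[Si](C)(C)C(C)(C)C)c(O[Si](C)(C)C(C)(C)C)c2)C1(C(=O)OCc3ccccc3)C(=O)OCc4ccccc4 | intermediate
16 | benzyl (1S,2R,5R,6S)-2-[3,4-bis(TBSO)phenyl]-8-oxo-6-[3,4,5-tris(TBSO)phenyl]-3,7-dioxabicyclo[3.3.0]octane-1-carboxylate | O=C1O[C@H](c5cc(O[Si](C)(C)C(C)(C)C)c(O[Si](C)(C)C(C)(C)C)c(O[Si](C)(C)C(C)(C)C)c5)[C@H]2CO[C@H](c3ccc(O[Si](C)(C)C(C)(C)C)c(O[Si](C)(C)C(C)(C)C)c3)[C@@]12C(=O)OCc4ccccc4 | intermediate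
17 | (1S,2R,5R,6S)-2-[3,4-bis(TBSO)phenyl]-8-oxo-6-[3,4,5-tris(TBSO)phenyl]-3,7-dioxabicyclo[3.3.0]octane-1-carboxylic acid (not isolated) | O=C1O[C@H](c5cc(O[Si](C)(C)C(C)(C)C)c(O[Si](C)(C)C(C)(C)C)c(O[Si](C)(C)C(C)(C)C)c5)[C@H]2CO[C@H](c3ccc(O[Si](C)(C)C(C)(C)C)c(O[Si](C)(C)C(C)(C)C)c3)[C@@]12C(=O)O | intermediate
18 | (1S,2S,5R,6S)-2-[3,4-bis(TBSO)phenyl]-6-[3,4,5-tris(TBSO)phenyl]-3,7-dioxabicyclo[3.3.0]octan-8-one | O=C1O[C@H](c5cc(O[Si](C)(C)C(C)(C)C)c(O[Si](C)(C)C(C)(C)C)c(O[Si](C)(C)C(C)(C)C)c5)[C@H]2CO[C@H](c3ccc(O[Si](C)(C)C(C)(C)C)c(O[Si](C)(C)C(C)(C)C)c3)[C@@H]12 | intermediate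
19 | (1S,2S,5R,6S)-2-(3,4-dihydroxyphenyl)-6-(3,4,5-trihydroxyphenyl)-3,7-dioxabicyclo[3.3.0]octan-8-one | O=C1O[C@H](c2cc(O)c(O)c(O)c2)[C@H]2CO[C@H](c3ccc(O)c(O)c3)[C@@H]12 | target

## Step count and least certain steps

Total step count: 9. Longest linear sequence: 8 steps (steps 1–4 and 6–9, from 1); step 5 is the side branch.

**Step 3 (key step).**
- Risk: the electron-rich benzylidene malonate is a weak oxa-Michael acceptor, so the zwitterion may be lost to isomerisation or oligomerisation of the epoxide before it is trapped. Ring closure may discriminate poorly between the trans and cis arrangements of C2 and C5. Enantioface control may be incomplete if closure competes with equilibration of the pi-allyl complexes.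
- Fallback: starting from 4, the same zwitterion would be generated by decarboxylative ionisation of 4-vinyl-1,3-dioxolan-2-one F1 with Pd2(dba)3·CHCl3 and a binaphthol-derived phosphoramidite. This changes the precursor (irreversible ionisation, no epoxide present to oligomerise) and the ligand class, and it is a well-developed manifold for asymmetric (3+2) additions to Michael acceptors. The fallback returns to the route at 6.

**Step 7.**
- Risk: poor facial selectivity in hydride delivery, for example through a non-Felkin rotamer, would give the C6 epimer. Slow closure of the alkoxide onto the hindered ester would leave open hydroxy diester.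
- Fallback: the stereocomplementary bond formation. Starting from 6, reductive ozonolysis (O3, CH2Cl2, −78 °C; PPh3) would give isolated 7. Addition of [3,4,5-tris(TBSO)phenyl]magnesium bromide F2 (from 10 and Mg in THF) at −78 °C would give the bromomagnesium alkoxide F3, which lactonises on warming and returns to the route at 16. Because the aryl group and not the hydrogen is then the incoming group, whatever face preference defeated the reduction would here give the required C6 configuration.

**Step 6.**
- Risk: slow oxidative addition or transmetalation at the hindered acid chloride would allow decarbonylation, loss of configuration at C5 through ketene formation or enolisation, or beta-elimination of O3.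
- Fallback: starting from 8, esterification with ethanethiol (EDC, catalytic DMAP) would give the bench-stable S-ethyl thioester F4. This would be coupled with arylzinc chloride 13 under PdCl2(PPh3)2 catalysis (Fukuyama coupling), returning to the route at 14.

**Step 8.**
- Risk: competing hydrogenolysis of the benzylic C6–O7 or C2–O3 bond before the benzyl ester is fully cleaved.
- Fallback: starting from 16, non-reductive SN2 dealkylation with anhydrous LiI in refluxing ethyl acetate would give the lithium carboxylate F5 and benzyl iodide. Acidification would give 17, which rejoins the route at the thermal decarboxylation to 18.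

**Step 2.**
- Risk: loss of aryl silyl groups by amine-catalysed solvolysis with the water set free in the condensation.
- Fallback: reverse the order. Starting from 1, condensation with 3 under the same catalysis would give dibenzyl 2-(3,4-dihydroxybenzylidene)malonate F6, and silylation (TBSCl, imidazole, DMF) would return to the route at 4.

## Further compounds

F1 | step 3 | 4-vinyl-1,3-dioxolan-2-one (racemic) | C=CC1COC(=O)O1
F2 | step 7 | [3,4,5-tris(tert-butyldimethylsilyloxy)phenyl]magnesium bromide | Br[Mg]c1cc(O[Si](C)(C)C(C)(C)C)c(O[Si](C)(C)C(C)(C)C)c(O[Si](C)(C)C(C)(C)C)c1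
F3 | step 7 | bromomagnesium alkoxide of dibenzyl (2R,4R)-2-[3,4-bis(TBSO)phenyl]-4-{(S)-hydroxy[3,4,5-tris(TBSO)phenyl]methyl}oxolane-3,3-dicarboxylate | Br[Mg]O[C@H](c5cc(O[Si](C)(C)C(C)(C)C)c(O[Si](C)(C)C(C)(C)C)c(O[Si](C)(C)C(C)(C)C)c5)[C@H]1CO[C@H](c2ccc(O[Si](C)(C)C(C)(C)C)c(O[Si](C)(C)C(C)(C)C)c2)C1(C(=O)OCc3ccccc3)C(=O)OCc4ccccc4
F4 | step 6 | dibenzyl (2R,4R)-2-[3,4-bis(TBSO)phenyl]-4-[(ethylsulfanyl)carbonyl]oxolane-3,3-dicarboxylate | CCSC(=O)[C@H]1CO[C@H](c2ccc(O[Si](C)(C)C(C)(C)C)c(O[Si](C)(C)C(C)(C)C)c2)C1(C(=O)OCc3ccccc3)C(=O)OCc4ccccc4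
F5 | step 8 | lithium (1S,2R,5R,6S)-2-[3,4-bis(TBSO)phenyl]-8-oxo-6-[3,4,5-tris(TBSO)phenyl]-3,7-dioxabicyclo[3.3.0]octane-1-carboxylate | O=C1O[C@H](c5cc(O[Si](C)(C)C(C)(C)C)c(O[Si](C)(C)C(C)(C)C)c(O[Si](C)(C)C(C)(C)C)c5)[C@H]2CO[C@H](c3ccc(O[Si](C)(C)C(C)(C)C)c(O[Si](C)(C)C(C)(C)C)c3)[C@@]12C(=O)[O-].[Li+]
F6 | step 2 | dibenzyl 2-(3,4-dihydroxybenzylidene)malonate | O=C(OCc1ccccc1)C(=Cc2ccc(O)c(O)c2)C(=O)OCc3ccccc3
A1 | alternative 1 | trans-3-{hydroxy[3,4-bis(TBSO)phenyl]methyl}-4-{2-[3,4,5-tris(TBSO)phenyl]-1,3-dithian-2-yl}-5-(l-menthyloxy)dihydrofuran-2(3H)-one (carbinol centre unassigned) | O=C1O[C@@H](O[C@@H]4C[C@H](C)CC[C@H]4C(C)C)[C@H](C5(c2cc(O[Si](C)(C)C(C)(C)C)c(O[Si](C)(C)C(C)(C)C)c(O[Si](C)(C)C(C)(C)C)c2)SCCCS5)[C@H]1C(O)c3ccc(O[Si](C)(C)C(C)(C)C)c(O[Si](C)(C)C(C)(C)C)c3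
A2 | alternative 1 | (5R)-5-(l-menthyloxy)furan-2(5H)-one | O=C1O[C@@H](O[C@@H]2C[C@H](C)CC[C@H]2C(C)C)C=C1
A3 | alternative 1 | 2-[3,4,5-tris(tert-butyldimethylsilyloxy)phenyl]-1,3-dithiane | C1CSC(SC1)c2cc(O[Si](C)(C)C(C)(C)C)c(O[Si](C)(C)C(C)(C)C)c(O[Si](C)(C)C(C)(C)C)c2
A4 | alternative 2 | (5R,6S)-2-[3,4-bis(TBSO)phenyl]-6-[3,4,5-tris(TBSO)phenyl]-3,7-dioxabicyclo[3.3.0]oct-1-en-8-one | O=C1O[C@H](c2cc(O[Si](C)(C)C(C)(C)C)c(O[Si](C)(C)C(C)(C)C)c(O[Si](C)(C)C(C)(C)C)c2)[C@H]2COC(c3ccc(O[Si](C)(C)C(C)(C)C)c(O[Si](C)(C)C(C)(C)C)c3)=C12
A5 | alternative 2 | (S)-1-[3,4,5-tris(TBSO)phenyl]allyl 2-diazo-3-[3,4-bis(TBSO)phenyl]-3-oxopropanoate | O=C(O[C@H](c3cc(O[Si](C)(C)C(C)(C)C)c(O[Si](C)(C)C(C)(C)C)c(O[Si](C)(C)C(C)(C)C)c3)C=C)C(=[N+]=[N-])C(=O)c4ccc(O[Si](C)(C)C(C)(C)C)c(O[Si](C)(C)C(C)(C)C)c4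
A6 | alternative 2 | 1-[3,4-bis(TBSO)benzoyl]-4-[3,4,5-tris(TBSO)phenyl]-3-oxabicyclo[3.1.0]hexan-2-one (cis-fused, aryl trans to the cyclopropane methylene) | O=C1O[C@H](c3cc(O[Si](C)(C)C(C)(C)C)c(O[Si](C)(C)C(C)(C)C)c(O[Si](C)(C)C(C)(C)C)c3)[C@H]2C[C@@]12C(=O)c4ccc(O[Si](C)(C)C(C)(C)C)c(O[Si](C)(C)C(C)(C)C)c4
A7 | alternative 3 | tert-butyl (1R,2R,5R,6S)-2-[3,4-bis(TBSO)phenyl]-8-oxo-6-[3,4,5-tris(TBSO)phenyl]-3,7-dioxabicyclo[3.3.0]octane-1-carboxylate | O=C1O[C@H](c2cc(O[Si](C)(C)C(C)(C)C)c(O[Si](C)(C)C(C)(C)C)c(O[Si](C)(C)C(C)(C)C)c2)[C@H]2CO[C@H](c3ccc(O[Si](C)(C)C(C)(C)C)c(O[Si](C)(C)C(C)(C)C)c3)[C@@]12C(=O)OC(C)(C)C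
A8 | alternative 3 | di-tert-butyl 2-{(S)-[3,4-bis(TBSO)phenyl][(E)-3-[3,4,5-tris(TBSO)phenyl]allyloxy]methyl}malonate | O(C/C=C/c3cc(O[Si](C)(C)C(C)(C)C)c(O[Si](C)(C)C(C)(C)C)c(O[Si](C)(C)C(C)(C)C)c3)[C@H](c4ccc(O[Si](C)(C)C(C)(C)C)c(O[Si](C)(C)C(C)(C)C)c4)C(C(=O)OC(C)(C)C)C(=O)OC(C)(C)C
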